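**Assumption:** the target has no stereocentres (it is achiral), so no stereocontrol is needed and "single enantiomer" is met trivially.

## Retrosynthetic overview

1. Target 19 ⇒ global O‑debenzylation of tetrabenzyl ether 18, in which ring C is already a free 2‑aryloxyphloroglucinol.
2. Ring C of 18 ⇒ built de novo by base‑mediated intramolecular Claisen cyclisation/aromatisation of the 6‑aryloxy‑3,5‑dioxohexanoate 17.
3. 17 ⇒ key C–C bond: intermolecular Claisen condensation of the methyl acetoacetate dianion with the A–B aryloxyacetate 14.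
4. 14 ⇒ O‑alkylation of A–B phenol 12; its diaryl ether ⇒ Ullmann coupling of ring‑B phenol 8 with ring‑A bromide 10.
5. 8 ⇒ 2,4,6‑trihydroxybenzaldehyde (selective dibenzylation, MOM, Dakin). Ring order: A and B are bought as arenes, C is formed last.

## Route

**Step 1**
Reactants: 1 2,4,6‑trihydroxybenzaldehyde; 2 benzyl bromide
Product: 3 2,4‑bis(benzyloxy)‑6‑hydroxybenzaldehyde
Conditions: BnBr (2.1 equiv), K2CO3 (2.2 equiv), DMF, 0 °C → rt
Reagents that add atoms: benzyl bromide, BrCc1ccccc1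
Why: Williamson etherification stops at the dibenzyl stage because the last ortho‑OH is hydrogen‑bonded to the aldehyde and is much less nucleophilic.

**Step 2**
Reactants: 3 2,4‑bis(benzyloxy)‑6‑hydroxybenzaldehyde; 4 chloromethyl methyl ether
Product: 5 2,4‑bis(benzyloxy)‑6‑(methoxymethoxy)benzaldehyde
Conditions: NaH (1.2 equiv), DMF, 0 °C; then MOMCl (1.3 equiv), 0 °C → rt
Reagents that add atoms: chloromethyl methyl ether (MOMCl), COCCl
Why: the sodium phenoxide of the chelated phenol is alkylated cleanly by the very reactive MOMCl (Williamson/acetal protection), giving a group orthogonal to benzyl.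

**Step 3**
Reactants: 5 2,4‑bis(benzyloxy)‑6‑(methoxymethoxy)benzaldehyde; 6 meta‑chloroperoxybenzoic acid
Product: 8 2,4‑bis(benzyloxy)‑6‑(methoxymethoxy)phenol, via aryl formate 7 (not isolated)
Conditions: mCPBA (1.3 equiv), CH2Cl2, 0 °C → rt; aq. NaHCO3/Na2S2O3 wash; then K2CO3 (0.2 equiv), MeOH, rt
Reagents that add atoms: mCPBA, OOC(=O)c1cccc(Cl)c1
Why: Dakin‑type Baeyer–Villiger oxidation, in which the very electron‑rich 2,4,6‑trialkoxyaryl group migrates in preference to H, followed by mild methanolysis of the formate.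

**Step 4**
Reactants: 9 5‑bromobenzene‑1,3‑diol (5‑bromoresorcinol); 2 benzyl bromide
Product: 10 1,3‑bis(benzyloxy)‑5‑bromobenzene
Conditions: BnBr (2.2 equiv), K2CO3 (2.5 equiv), acetone, reflux
Reagents that add atoms: benzyl bromide, BrCc1ccccc1
Why: straightforward double Williamson O‑benzylation of an unhindered resorcinol.

**Step 5**
Reactants: 8 2,4‑bis(benzyloxy)‑6‑(methoxymethoxy)phenol; 10 1,3‑bis(benzyloxy)‑5‑bromobenzene
Product: 11 1,5‑bis(benzyloxy)‑2‑[3,5‑bis(benzyloxy)phenoxy]‑3‑(methoxymethoxy)benzene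
Conditions: CuI (10 mol%), picolinic acid (20 mol%), K3PO4 (2 equiv), DMSO, 100 °C, Ar
Reagents that add atoms: 1,3‑bis(benzyloxy)‑5‑bromobenzene (10), Brc1cc(OCc2ccccc2)cc(OCc2ccccc2)c1
Why: ligand‑accelerated Ullmann diaryl ether coupling, a system suited to di‑ortho‑substituted electron‑rich phenols, with an aryl bromide that has no ortho substituents.

**Step 6**
Reactants: 11 1,5‑bis(benzyloxy)‑2‑[3,5‑bis(benzyloxy)phenoxy]‑3‑(methoxymethoxy)benzene
Product: 12 3,5‑bis(benzyloxy)‑2‑[3,5‑bis(benzyloxy)phenoxy]phenol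
Conditions: conc. HCl (cat.), MeOH/THF, 50 °C
Reagents that add atoms: none
Why: acid‑catalysed acetal exchange removes the MOM group, while benzyl and diaryl ethers are inert to dilute methanolic HCl.

**Step 7**
Reactants: 12 3,5‑bis(benzyloxy)‑2‑[3,5‑bis(benzyloxy)phenoxy]phenol; 13 methyl bromoacetate
Product: 14 methyl 2‑{3,5‑bis(benzyloxy)‑2‑[3,5‑bis(benzyloxy)phenoxy]phenoxy}acetate
Conditions: BrCH2CO2Me (1.2 equiv), K2CO3 (1.5 equiv), acetone, reflux
Reagents that add atoms: methyl bromoacetate, COC(=O)CBr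
Why: Williamson alkylation of a mono‑ortho‑substituted phenoxide with a highly reactive α‑halo ester.

**Step 8 (key C–C bond formation)**
Reactants: 14 methyl 2‑{3,5‑bis(benzyloxy)‑2‑[3,5‑bis(benzyloxy)phenoxy]phenoxy}acetate; 15 methyl acetoacetate
Product: 17 methyl 6‑{3,5‑bis(benzyloxy)‑2‑[3,5‑bis(benzyloxy)phenoxy]phenoxy}‑3,5‑dioxohexanoate, via acetoacetate dianion 16 (not isolated)
Conditions: methyl acetoacetate (2.5 equiv), NaH (2.5 equiv) then n‑BuLi (2.5 equiv), THF, 0 °C; add 14, 0 °C → rt; 1 M HCl quench at 0 °C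
Reagents that add atoms: methyl acetoacetate, COC(=O)CC(C)=O
Why: intermolecular Claisen condensation of the acetoacetate dianion (Huckin–Weiler γ‑acylation) at its γ‑carbon with the activated α‑aryloxy ester, the excess dianion absorbing the acidity of the diketo ester formed.

**Step 9**
Reactants: 17 methyl 6‑{3,5‑bis(benzyloxy)‑2‑[3,5‑bis(benzyloxy)phenoxy]phenoxy}‑3,5‑dioxohexanoate
Product: 18 2‑{3,5‑bis(benzyloxy)‑2‑[3,5‑bis(benzyloxy)phenoxy]phenoxy}benzene‑1,3,5‑triol
Conditions: NaOMe (3 equiv), tetraglyme, 150 °C, Ar, MeOH distilled off; then cold degassed 1 M HCl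
Reagents that add atoms: none
Why: intramolecular Claisen (Dieckmann‑type) attack of the α‑aryloxy C6 carbanion on the C1 ester closes the six‑membered ring, and irreversible tautomerisation to the aromatic phloroglucinol drives the equilibrium.

**Step 10**
Reactants: 18 2‑{3,5‑bis(benzyloxy)‑2‑[3,5‑bis(benzyloxy)phenoxy]phenoxy}benzene‑1,3,5‑triol
Product: 19 triphloroethol A
Conditions: H2 (1 atm), 10% Pd/C, EtOAc/MeOH, rt; filter and concentrate under Ar
Reagents that add atoms: none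
Why: neutral catalytic hydrogenolysis cleaves the four benzyl ethers without touching the diaryl ethers or exposing the air‑sensitive polyphenol to acid or base.

## Compound list

1 | 2,4,6‑trihydroxybenzaldehyde | O=Cc1c(O)cc(O)cc1O | starting material
2 | benzyl bromide | BrCc1ccccc1 | starting material
3 | 2,4‑bis(benzyloxy)‑6‑hydroxybenzaldehyde | O=Cc1c(O)cc(OCc2ccccc2)cc1OCc1ccccc1 | intermediate
4 | chloromethyl methyl ether (MOMCl) | COCCl | starting material
5 | 2,4‑bis(benzyloxy)‑6‑(methoxymethoxy)benzaldehyde | O=Cc1c(OCOC)cc(OCc2ccccc2)cc1OCc1ccccc1 | intermediate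
6 | meta‑chloroperoxybenzoic acid (mCPBA) | OOC(=O)c1cccc(Cl)c1 | starting material
7 | 2,4‑bis(benzyloxy)‑6‑(methoxymethoxy)phenyl formate | O=COc1c(OCOC)cc(OCc2ccccc2)cc1OCc1ccccc1 | intermediate
8 | 2,4‑bis(benzyloxy)‑6‑(methoxymethoxy)phenol | Oc1c(OCOC)cc(OCc2ccccc2)cc1OCc1ccccc1 | intermediate
9 | 5‑bromobenzene‑1,3‑diol | Oc1cc(O)cc(Br)c1 | starting material
10 | 1,3‑bis(benzyloxy)‑5‑bromobenzene | Brc1cc(OCc2ccccc2)cc(OCc2ccccc2)c1 | intermediate
11 | 1,5‑bis(benzyloxy)‑2‑[3,5‑bis(benzyloxy)phenoxy]‑3‑(methoxymethoxy)benzene | COCOc1cc(OCc2ccccc2)cc(OCc2ccccc2)c1Oc1cc(OCc2ccccc2)cc(OCc2ccccc2)c1 | intermediate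
12 | 3,5‑bis(benzyloxy)‑2‑[3,5‑bis(benzyloxy)phenoxy]phenol | Oc1cc(OCc2ccccc2)cc(OCc2ccccc2)c1Oc1cc(OCc2ccccc2)cc(OCc2ccccc2)c1 | intermediate
13 | methyl bromoacetate | COC(=O)CBr | starting material
14 | methyl 2‑{3,5‑bis(benzyloxy)‑2‑[3,5‑bis(benzyloxy)phenoxy]phenoxy}acetate | COC(=O)COc1cc(OCc2ccccc2)cc(OCc2ccccc2)c1Oc1cc(OCc2ccccc2)cc(OCc2ccccc2)c1 | intermediate
15 | methyl acetoacetate | COC(=O)CC(C)=O | starting material
16 | methyl acetoacetate dianion (sodium lithium salt) | [Na+].[Li+].[CH2-]C(=O)[CH-]C(=O)OC | intermediate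
17 | methyl 6‑{3,5‑bis(benzyloxy)‑2‑[3,5‑bis(benzyloxy)phenoxy]phenoxy}‑3,5‑dioxohexanoate | COC(=O)CC(=O)CC(=O)COc1cc(OCc2ccccc2)cc(OCc2ccccc2)c1Oc1cc(OCc2ccccc2)cc(OCc2ccccc2)c1 | intermediate
18 | 2‑{3,5‑bis(benzyloxy)‑2‑[3,5‑bis(benzyloxy)phenoxy]phenoxy}benzene‑1,3,5‑triol | Oc1cc(O)c(Oc2cc(OCc3ccccc3)cc(OCc3ccccc3)c2Oc2cc(OCc3ccccc3)cc(OCc3ccccc3)c2)c(O)c1 | intermediate
19 | triphloroethol A | Oc1cc(O)cc(Oc2c(O)cc(O)cc2Oc2c(O)cc(O)cc2O)c1 | target

## Summary

Total step count: 10. Longest linear sequence: 9 steps (1, 2, 3, 5, 6, 7, 8, 9, 10); step 4 is a one‑step branch.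

Three steps most likely to fail, with fallbacks:

Step 9 (ring‑C Claisen cyclisation/aromatisation; the nucleophilic carbon is only singly carbonyl‑activated and retro‑Claisen cleavage can compete). The fallback gives up the de novo ring and attaches a preformed ring C. It sets out from phenol 12. Commercial 1,3,5‑tris(benzyloxy)benzene F1 is iodinated with NIS in MeCN to 1,3,5‑tris(benzyloxy)‑2‑iodobenzene F2. F2 is coupled with 12 under Ullmann conditions (CuI, N,N‑dimethylglycine, Cs2CO3, dioxane or NMP, 110–120 °C) to the heptabenzyl ether of triphloroethol A F3. Hydrogenolysis of F3 (H2, Pd/C, EtOAc/MeOH) comes back to the route at target 19.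

Step 8 (dianion Claisen; the α‑aryloxy ester can be enolised and the product consumes base). The fallback swaps ester acylation for an aldol/oxidation sequence. It sets out from ester 14, which is reduced with DIBAL‑H (CH2Cl2, −78 °C) to 2‑{3,5‑bis(benzyloxy)‑2‑[3,5‑bis(benzyloxy)phenoxy]phenoxy}acetaldehyde F4. Aldol addition of the methyl acetoacetate dianion (THF, −78 °C) gives racemic methyl 6‑aryloxy‑5‑hydroxy‑3‑oxohexanoate F5, whose stereocentre is of no consequence. Oxidation of the secondary alcohol with Dess–Martin periodinane (CH2Cl2, rt) comes back to the route at diketo ester 17.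

Step 5 (Ullmann coupling of a di‑ortho‑substituted, oxidation‑prone phenol). The fallback replaces the Cu(I)/aryl halide coupling with an oxidative Chan–Lam arylation at room temperature. It sets out from bromide 10, which is converted by Br–Li exchange (n‑BuLi, THF, −78 °C), B(OiPr)3 and aqueous acid into [3,5‑bis(benzyloxy)phenyl]boronic acid F6. F6 is coupled with phenol 8 (Cu(OAc)2, pyridine, 4 Å MS, CH2Cl2, air, rt) and comes back to the route at diaryl ether 11.

## Further compounds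

F1 | step 9 | 1,3,5‑tris(benzyloxy)benzene | c1ccc(COc2cc(OCc3ccccc3)cc(OCc3ccccc3)c2)cc1
F2 | step 9 | 1,3,5‑tris(benzyloxy)‑2‑iodobenzene | Ic1c(OCc2ccccc2)cc(OCc2ccccc2)cc1OCc1ccccc1
F3 | step 9 | triphloroethol A heptabenzyl ether | C(c1ccccc1)Oc1cc(OCc2ccccc2)c(Oc2cc(OCc3ccccc3)cc(OCc3ccccc3)c2Oc2cc(OCc3ccccc3)cc(OCc3ccccc3)c2)c(OCc2ccccc2)c1
F4 | step 8 | 2‑{3,5‑bis(benzyloxy)‑2‑[3,5‑bis(benzyloxy)phenoxy]phenoxy}acetaldehyde | O=CCOc1cc(OCc2ccccc2)cc(OCc2ccccc2)c1Oc1cc(OCc2ccccc2)cc(OCc2ccccc2)c1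
F5 | step 8 | methyl 6‑{3,5‑bis(benzyloxy)‑2‑[3,5‑bis(benzyloxy)phenoxy]phenoxy}‑5‑hydroxy‑3‑oxohexanoate (racemic) | COC(=O)CC(=O)CC(O)COc1cc(OCc2ccccc2)cc(OCc2ccccc2)c1Oc1cc(OCc2ccccc2)cc(OCc2ccccc2)c1
F6 | step 5 | [3,5‑bis(benzyloxy)phenyl]boronic acid | OB(O)c1cc(OCc2ccccc2)cc(OCc2ccccc2)c1
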